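A mole per litre of nucleophile is the unit of account in these flasks, and the question is how much electrophile it can pay for.

| flask | electrophile | nucleophile | solid base | time |
|---|---|---|---|---|
| green | 0.20 M | 0.300 M | 0.100 M | 5.0 min |
| teal | 0.20 M | 0.450 M | 0.100 M | 5.0 min |

    nucleophile + acid set free ⇌ protonated nucleophile, settled at all times (K1 = 1100 /M)
    electrophile + nucleophile → acid set free + target (k2 = 0.013 /M/s)
    acid set free + free base ⇌ salt of the base, settled at all times (K3 = 8.9 /M)
    electrophile + target → side product (k4 = 0.046 /M/s)
    solid base ⇌ free base, rate k5*(cs5 - [free base]) while solid is left; crystals form when [free base] > cs5 (cs5 = 0.13 M, k5 = 0.0082 /s)

* part of the electrophile that has reacted at the end, green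
* part of the electrophile that has reacted at the end, teal
* what raising the concentration of nucleophile from its lowest to its highest value here does to the part of the electrophile that has reacted (changes below 5 percentage points count as none) (no change / it rises / it falls)

- in percentages every species weighs as the electrophile in it: one side product counts as two
- as a solid, counted per litre of solution: solid base
- at the start none of the solid base is in solution
- run time (green): 5.0 min

Turn the nucleophile first, by hand. Each coupling sets one acid free, and that acid goes to the nucleophile rather than to the free base, because 1100 /M times the starting nucleophile of green gives 330, while 8.9 /M times the entire base charge gives 0.890. So a coupling costs two nucleophile, and by that same comparison you should expect the solid base to buy nothing. Each target can then take one more electrophile, so a coupling removes two electrophile at the most, and one nucleophile pays for one electrophile. The ratio c(nucleophile)/c(electrophile) as charged, 150% in green and 225% in teal, is therefore the nucleophile ceiling, the largest part of the electrophile that the nucleophile charge can pay for at two nucleophile per coupling. Both ceilings stand above the whole charge, so in these two flasks I look to the clock instead.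

Now turn the time. The coupling, taken as pseudo-first-order with the nucleophile as charged, gives the electrophile a half-life of 3.0 min in green, against a run of 5.0 min. The target's half-life in its further reaction, with the electrophile as charged in green, is shorter, 1.3 min, so I bet that the second electrophile taken offsets the falling nucleophile. The cheapest reckoning is then one minus the exponential of minus the coupling's rate constant times c(nucleophile) as charged times time, which gives 69.0% in green and 82.7% in teal, a rise. The electrophile charge drops out of this formula.

The forecast gives 69% for green (from 64% to 74%), 83% for teal (from 78% to 88%) and, for the trend, it rises, holding that “each coupling effectively uses up two nucleophiles”.

The simulation gives 69.2% in green and 83.9% in teal, a change of 15 percentage points: it rises. Moved alone by one common factor in green, the settings rank nucleophile (10 points), then time (8.6 points), then electrophile (2.6 points), then solid base (under 0.05 points). The neighbour of teal charged with 0.80 M of electrophile has a ceiling of 56.2%, below the whole charge, and it gives 55.1%. At 5.00 min in that neighbour, the nucleophile, there the limiting reagent, is down to 4.2% of its charge unbound, while 45% of the electrophile remains.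

The rate constants come from no measurement, and the outcome is calculated.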